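**Retrosynthetic overview**
1. Target ⇐ 13‑O‑acetylation, PMB removal and 8‑O‑tigloylation of macrocyclic alcohol 35; C8 is set by CBS reduction of ring ketone 34.
2. Ten‑membered ring ⇐ Nozaki–Hiyama–Kishi closure of C7–C8 between a butenolide (tetronate) triflate and the C8 aldehyde (32).
3. Butenolide ⇐ lactonisation/triflation of β‑keto ester 29 ⇐ key intermolecular aldol (C7–C11) of the lithium enolate of methyl 3‑(4‑methoxybenzyloxy)propanoate with α‑silyloxy aldehyde 23, then oxidation.
4. Aldehyde 23 ⇐ nerol: Sharpless epoxidation (C4, C5), ozonolysis and Roush anti‑crotylboration (C1, C10), hydroboration (C8), vinyl addition and chelation‑controlled reduction (C6).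
5. Ring order: epoxide (step 1), butenolide (step 19), ten‑membered carbocycle (step 21).

Assumption: locants follow the germacrane skeleton of the target (ring C1–C10 with C1 = CH–OAc, C4/C5 = epoxide, C6 = lactone CH–O, C7 = ring‑fusion alkene carbon, C8 = CH–O‑tiglate, C10 = CH–CH3; C11 = lactone α‑carbon, C12 = lactone C=O, C13 = CH2O); the target is (1S,4R,5S,6S,8S,10R).

**Step 1**
Reactants: 1 nerol
Product: 2 (2S,3R)-2,3-epoxynerol
Conditions: Ti(OiPr)4 (10 mol %), L-(+)-diethyl tartrate (12 mol %), t-BuOOH, 4 Å MS, CH2Cl2, −20 °C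
Reagents that add atoms: tert-butyl hydroperoxide CC(C)(C)OO
Why: Sharpless asymmetric epoxidation of the Z-allylic alcohol, in which the L-(+)-tartrate–titanium complex delivers oxygen to the face giving the (2S,3R)-epoxide (C4 R, C5 S) and leaves the isolated alkene untouched.

**Step 2**
Reactants: 2 (2S,3R)-2,3-epoxynerol
Product: 3 TBS ether of 2
Conditions: TBSCl, imidazole, CH2Cl2, 0 °C → rt
Reagents that add atoms: tert-butyldimethylsilyl chloride CC(C)(C)[Si](C)(C)Cl
Why: Silylation of the primary alcohol under imidazole catalysis, conditions too mild for Payne rearrangement of the epoxy alcohol.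

**Step 3**
Reactants: 3 TBS ether of 2
Product: 5 C1 aldehyde 3-[(2R,3S)-3-(tert-butyldimethylsilyloxymethyl)-2-methyloxiran-2-yl]propanal, via secondary ozonide 4 (not isolated)
Conditions: O3, CH2Cl2, −78 °C; then Me2S, −78 °C → rt
Reagents that add atoms: ozone [O-][O+]=O
Why: Ozonolysis with reductive work-up cleaves the only alkene to the C1 aldehyde, while epoxide and silyl ether are inert to ozone.

**Step 4**
Reactants: 6 (E)-but-2-ene
Product: 10 diisopropyl (4S,5S)-2-[(E)-but-2-enyl]-1,3,2-dioxaborolane-4,5-dicarboxylate, via (E)-but-2-enylpotassium 7 (not isolated), via potassium (E)-but-2-enyl(triisopropoxy)borate 8 (not isolated), via (E)-but-2-enylboronic acid 9 (not isolated)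
Conditions: KOt-Bu, n-BuLi, THF, −50 °C; B(OiPr)3, −78 °C; 1 M HCl; then diisopropyl D-tartrate, MgSO4, Et2O, rt
Reagents that add atoms: triisopropyl borate CC(C)OB(OC(C)C)OC(C)C; diisopropyl D-tartrate CC(C)OC(=O)[C@@H](O)[C@H](O)C(=O)OC(C)C
Why: Schlosser metalation gives configurationally stable (E)-crotylpotassium, which is borylated and esterified with the tartrate (Roush reagent synthesis) with retention of the E geometry.

**Step 5**
Reactants: 5 C1 aldehyde; 10 (S,S)-tartrate (E)-crotylboronate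
Product: 11 (1S,4R,5S,10R) homoallylic alcohol (C1–OH, C10–CH3 anti)
Conditions: 4 Å MS, toluene, −78 °C; then aq. NaHCO3
Reagents that add atoms: none
Why: Roush asymmetric crotylboration through a chair Zimmerman–Traxler transition state, in which the E-crotyl geometry gives the 1,10-anti relationship and the (S,S)-tartrate directs attack to the Re face (1S,10R), without any Lewis acid that would endanger the epoxide.

**Step 6**
Reactants: 11 homoallylic alcohol
Product: 12 C1 acetate of 11
Conditions: Ac2O, pyridine, cat. DMAP, CH2Cl2, 0 °C → rt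
Reagents that add atoms: acetic anhydride CC(=O)OC(C)=O
Why: DMAP-catalysed acetylation installs the C1 acetate of the target at once and removes the free γ-hydroxyl that could otherwise open the 4,5-epoxide.

**Step 7**
Reactants: 12 C1 acetate
Product: 14 C8 primary alcohol (1S,4R,5S,10R), via B-alkyl-9-BBN adduct 13 (not isolated)
Conditions: 9-BBN, THF, 0 °C → rt; then 30% H2O2, aq. NaOAc, 0 °C → rt
Reagents that add atoms: hydrogen peroxide OO
Why: Hydroboration–oxidation, in which 9-BBN adds anti-Markovnikov to the terminal alkene only and the buffered peroxide oxidation spares acetate and epoxide.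

**Step 8**
Reactants: 14 C8 primary alcohol
Product: 15 C8 TBDPS ether
Conditions: TBDPSCl, imidazole, DMF, rt
Reagents that add atoms: tert-butyl(chloro)diphenylsilane CC(C)(C)[Si](Cl)(c1ccccc1)c1ccccc1
Why: Standard silylation of the primary alcohol with the more fluoride-resistant TBDPS group, allowing the C6 TBS ether to be removed selectively next.

**Step 9**
Reactants: 15 C8 TBDPS ether
Product: 16 C6 epoxy alcohol
Conditions: HF·pyridine, pyridine, THF, 0 °C → rt
Reagents that add atoms: none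
Why: Buffered fluoride desilylation cleaves the primary TBS ether much faster than the TBDPS ether and leaves acetate and epoxide intact.

**Step 10**
Reactants: 16 C6 epoxy alcohol
Product: 17 epoxy aldehyde (C6 H=O)
Conditions: Dess–Martin periodinane, NaHCO3, CH2Cl2, 0 °C → rt
Reagents that add atoms: none
Why: Dess–Martin oxidation under buffered neutral conditions gives the α,β-epoxy aldehyde without epoxide opening.

**Step 11**
Reactants: 17 epoxy aldehyde
Product: 18 allylic alcohols (both C6 epimers)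
Conditions: CH2=CHMgBr (1.3 equiv), THF, −78 °C; then H2O
Reagents that add atoms: vinylmagnesium bromide C=C[Mg]Br
Why: Grignard addition at −78 °C is far faster at the aldehyde than at the acetate, and the C6 epimer ratio is irrelevant because C6 is reset in steps 12 and 13.

**Step 12**
Reactants: 18 allylic alcohols
Product: 19 epoxy vinyl ketone
Conditions: Dess–Martin periodinane, NaHCO3, CH2Cl2, 0 °C
Reagents that add atoms: none
Why: Dess–Martin oxidation converts the allylic alcohol into the α,β-epoxy enone under neutral conditions.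

**Step 13**
Reactants: 19 epoxy vinyl ketone
Product: 20 anti-epoxy allylic alcohol (6S)
Conditions: Zn(BH4)2, Et2O, −30 → 0 °C
Reagents that add atoms: none
Why: Chelation-controlled 1,2-reduction (Nakata–Oishi type), in which zinc bridges the ketone and epoxide oxygens and hydride attacks anti to the epoxide C–C bond to give the 5,6-anti (6S) alcohol.

**Step 14**
Reactants: 20 anti-epoxy allylic alcohol
Product: 21 C6 TES ether
Conditions: TESCl, imidazole, cat. DMAP, CH2Cl2, 0 °C → rt
Reagents that add atoms: chlorotriethylsilane CC[Si](Cl)(CC)CC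
Why: Mild silylation of the secondary alcohol with a group that is later removed together with the TBDPS ether by fluoride.

**Step 15**
Reactants: 21 C6 TES ether
Product: 23 α-silyloxy aldehyde (C7 H=O), via secondary ozonide 22 (not isolated)
Conditions: O3, CH2Cl2, −78 °C; then Me2S
Reagents that add atoms: ozone [O-][O+]=O
Why: Ozonolysis of the only alkene gives the C7 aldehyde, which is used crude to avoid epimerisation at C6.

**Step 16**
Reactants: 24 4-methoxybenzyl alcohol; 25 methyl acrylate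
Product: 26 methyl 3-(4-methoxybenzyloxy)propanoate
Conditions: NaH (5 mol %), THF, 0 °C → rt
Reagents that add atoms: none
Why: Base-catalysed oxa-Michael addition of the benzylic alkoxide to the acrylate.

**Step 17**
Reactants: 26 methyl 3-(4-methoxybenzyloxy)propanoate; 23 α-silyloxy aldehyde
Product: 28 aldol adduct (β-hydroxy ester), via lithium enolate 27 (not isolated)
Conditions: LiN(iPr)2, THF, −78 °C; then 23, −78 °C; AcOH quench at −78 °C
Reagents that add atoms: none
Why: Intermolecular aldol addition of the preformed lithium ester enolate forms the C7–C11 bond at −78 °C faster than β-alkoxide elimination or attack on the acetate, and the new centres at C7 and C11 are inconsequential because both become sp2.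

**Step 18**
Reactants: 28 aldol adduct
Product: 29 β-keto ester
Conditions: Dess–Martin periodinane, NaHCO3, CH2Cl2, rt
Reagents that add atoms: none
Why: Dess–Martin oxidation of the β-hydroxy ester gives the β-keto ester without touching silyl ethers, epoxide or PMB ether.

**Step 19**
Reactants: 29 β-keto ester
Product: 31 tetronate triflate alcohol (C7–OTf, C8 H2OH), via tetronic acid 30 (not isolated)
Conditions: Bu4NF/AcOH (1:1, 3 equiv), THF, 0 °C → rt; then Et3N, PhNTf2, cat. DMAP, CH2Cl2, 0 °C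
Reagents that add atoms: N-phenylbis(trifluoromethanesulfonimide) O=S(=O)(N(c1ccccc1)S(=O)(=O)C(F)(F)F)C(F)(F)F
Why: Fluoride desilylation frees the C6 and C8 hydroxyls, the C6 hydroxyl lactonises onto the β-keto ester to a tetronate kept as its ammonium salt (no free acid next to the epoxide), and the triflimide sulfonylates this enolate selectively over the neutral primary alcohol.

**Step 20**
Reactants: 31 tetronate triflate alcohol
Product: 32 triflate aldehyde (C8 H=O)
Conditions: Dess–Martin periodinane, NaHCO3, CH2Cl2, 0 °C → rt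
Reagents that add atoms: none
Why: Dess–Martin oxidation of the primary alcohol, to which the vinylogous acyl triflate is stable.

**Step 21**
Reactants: 32 triflate aldehyde
Product: 33 macrocyclic allylic alcohols (C8 epimers)
Conditions: CrCl2 (10 equiv), NiCl2 (0.1 equiv), degassed DMF, rt, slow addition (final 0.003 M)
Reagents that add atoms: none
Why: Nozaki–Hiyama–Kishi macrocyclisation, in which zerovalent nickel inserts into the C7–OTf bond and the derived alkenylchromium adds only to the aldehyde under high dilution; C8 forms as an epimer mixture that is erased in step 22.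

**Step 22**
Reactants: 33 macrocyclic allylic alcohols
Product: 34 macrocyclic C8 ketone
Conditions: Dess–Martin periodinane, NaHCO3, CH2Cl2, 0 °C
Reagents that add atoms: none
Why: Dess–Martin oxidation converges both C8 epimers on one ring ketone.

**Step 23**
Reactants: 34 macrocyclic C8 ketone
Product: 35 (8S)-alcohol
Conditions: (R)-2-methyl-CBS-oxazaborolidine (0.5 equiv), catecholborane, toluene, −78 °C
Reagents that add atoms: none
Why: Corey–Bakshi–Shibata reduction, in which the (R)-oxazaborolidine binds the ketone with the alkenyl carbon C7 as the large group and delivers hydride 1,2 to give the 8S alcohol under reagent control.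

**Step 24**
Reactants: 35 (8S)-alcohol
Product: 36 8-O-tiglate
Conditions: tigloyl chloride, Et3N, cat. DMAP, CH2Cl2, 0 °C → rt
Reagents that add atoms: tigloyl chloride C/C=C(\C)C(=O)Cl
Why: DMAP-catalysed acylation esterifies the allylic alcohol with retention at C8, and the tiglate is the stable E isomer so its geometry is not scrambled.

**Step 25**
Reactants: 36 8-O-tiglate
Product: 37 C13 primary alcohol
Conditions: DDQ, CH2Cl2/pH 7 buffer (10:1), 0 °C → rt
Reagents that add atoms: none
Why: Oxidative PMB ether cleavage by DDQ (benzylic hydride abstraction, then hydrolysis) is orthogonal to the esters, the epoxide and the butenolide.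

**Step 26**
Reactants: 37 C13 primary alcohol
Product: 38 target CNP0287840.1
Conditions: Ac2O, pyridine, cat. DMAP, CH2Cl2, 0 °C → rt
Reagents that add atoms: acetic anhydride CC(=O)OC(C)=O
Why: DMAP-catalysed acetylation of the primary allylic alcohol completes the target without affecting any stereocentre.

**Compound list**
1 | nerol, (2Z)-3,7-dimethylocta-2,6-dien-1-ol | CC(C)=CCC/C(C)=C\CO | starting material
2 | (2S,3R)-2,3-epoxynerol, [(2S,3R)-3-methyl-3-(4-methylpent-3-enyl)oxiran-2-yl]methanol | CC(C)=CCC[C@@]1(C)O[C@H]1CO | intermediate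
3 | TBS ether of 2 | CC(C)=CCC[C@@]1(C)O[C@H]1CO[Si](C)(C)C(C)(C)C | intermediate
4 | secondary ozonide (1,2,4-trioxolane) of the alkene of 3 | CC1(C)OOC(CC[C@@]2(C)O[C@H]2CO[Si](C)(C)C(C)(C)C)O1 | intermediate
5 | C1 aldehyde, 3-[(2R,3S)-3-(tert-butyldimethylsilyloxymethyl)-2-methyloxiran-2-yl]propanal, (4R,5S) | O=CCC[C@@]1(C)O[C@H]1CO[Si](C)(C)C(C)(C)C | intermediate
6 | (E)-but-2-ene | C/C=C/C | starting material
7 | (E)-but-2-enylpotassium | C/C=C/C[K] | intermediate
8 | potassium (E)-but-2-enyl(triisopropoxy)borate | C/C=C/C[B-](OC(C)C)(OC(C)C)OC(C)C.[K+] | intermediate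
9 | (E)-but-2-enylboronic acid | C/C=C/CB(O)O | intermediate
10 | diisopropyl (4S,5S)-2-[(E)-but-2-enyl]-1,3,2-dioxaborolane-4,5-dicarboxylate, the (S,S)-tartrate (E)-crotylboronate | C/C=C/CB1O[C@H](C(=O)OC(C)C)[C@@H](C(=O)OC(C)C)O1 | intermediate
11 | homoallylic alcohol H2C8=C9H–C10H(CH3)–C1H(OH)–C2H2–C3H2–C4(CH3)–C5H–C6H2OTBS with 4,5-epoxide, (1S,4R,5S,10R); (3R,4S)-6-[(2R,3S)-3-(tert-butyldimethylsilyloxymethyl)-2-methyloxiran-2-yl]-3-methylhex-1-en-4-ol | C=C[C@@H](C)[C@@H](O)CC[C@@]1(C)O[C@H]1CO[Si](C)(C)C(C)(C)C | intermediate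
12 | C1 acetate of 11, (1S,4R,5S,10R) | C=C[C@@H](C)[C@@H](OC(C)=O)CC[C@@]1(C)O[C@H]1CO[Si](C)(C)C(C)(C)C | intermediate
13 | B-alkyl-9-borabicyclo[3.3.1]nonane adduct of 12, boron on C8 | C1CCC2CCCC1B2CC[C@@H](C)[C@@H](OC(C)=O)CC[C@@]1(C)O[C@H]1CO[Si](C)(C)C(C)(C)C | intermediate
14 | primary alcohol HOC8H2–C9H2–C10H(CH3)–C1H(OAc)–C2H2–C3H2–C4(CH3)–C5H–C6H2OTBS with 4,5-epoxide, (1S,4R,5S,10R) | OCC[C@@H](C)[C@@H](OC(C)=O)CC[C@@]1(C)O[C@H]1CO[Si](C)(C)C(C)(C)C | intermediate
15 | C8 TBDPS ether of 14 | CC(C)(C)[Si](OCC[C@@H](C)[C@@H](OC(C)=O)CC[C@@]1(C)O[C@H]1CO[Si](C)(C)C(C)(C)C)(c1ccccc1)c1ccccc1 | intermediate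
16 | epoxy alcohol, 15 with free C6H2OH, (1S,4R,5S,10R) | CC(C)(C)[Si](OCC[C@@H](C)[C@@H](OC(C)=O)CC[C@@]1(C)O[C@H]1CO)(c1ccccc1)c1ccccc1 | intermediate
17 | epoxy aldehyde, C6H=O, (1S,4R,5R,10R) | CC(C)(C)[Si](OCC[C@@H](C)[C@@H](OC(C)=O)CC[C@@]1(C)O[C@H]1C=O)(c1ccccc1)c1ccccc1 | intermediate
18 | allylic alcohols C5H–C6H(OH)–C7H=CH2, (1S,4R,5S,10R), both C6 epimers | CC(C)(C)[Si](OCC[C@@H](C)[C@@H](OC(C)=O)CC[C@@]1(C)O[C@H]1C(O)C=C)(c1ccccc1)c1ccccc1 | intermediate
19 | epoxy vinyl ketone C5H–C6(=O)–C7H=CH2, (1S,4R,5R,10R) | CC(C)(C)[Si](OCC[C@@H](C)[C@@H](OC(C)=O)CC[C@@]1(C)O[C@H]1C(=O)C=C)(c1ccccc1)c1ccccc1 | intermediate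
20 | anti-epoxy allylic alcohol, (1S,4R,5S,6S,10R) | CC(C)(C)[Si](OCC[C@@H](C)[C@@H](OC(C)=O)CC[C@@]1(C)O[C@H]1[C@@H](O)C=C)(c1ccccc1)c1ccccc1 | intermediate
21 | C6 TES ether of 20, (1S,4R,5S,6S,10R) | CC(C)(C)[Si](OCC[C@@H](C)[C@@H](OC(C)=O)CC[C@@]1(C)O[C@H]1[C@@H](O[Si](CC)(CC)CC)C=C)(c1ccccc1)c1ccccc1 | intermediate
22 | secondary ozonide of the vinyl group of 21 | CC(C)(C)[Si](OCC[C@@H](C)[C@@H](OC(C)=O)CC[C@@]1(C)O[C@H]1[C@@H](O[Si](CC)(CC)CC)C2OCOO2)(c1ccccc1)c1ccccc1 | intermediate
23 | aldehyde TBDPSOC8H2–C9H2–C10H(CH3)–C1H(OAc)–C2H2–C3H2–C4(CH3)–C5H–C6H(OTES)–C7H=O with 4,5-epoxide, (1S,4R,5S,6R,10R) | CC(C)(C)[Si](OCC[C@@H](C)[C@@H](OC(C)=O)CC[C@@]1(C)O[C@H]1[C@@H](O[Si](CC)(CC)CC)C=O)(c1ccccc1)c1ccccc1 | intermediate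
24 | 4-methoxybenzyl alcohol | COc1ccc(CO)cc1 | starting material
25 | methyl acrylate | C=CC(=O)OC | starting material
26 | methyl 3-(4-methoxybenzyloxy)propanoate | COC(=O)CCOCc1ccc(OC)cc1 | intermediate
27 | lithium enolate of 26 | [Li]OC(OC)=CCOCc1ccc(OC)cc1 | intermediate
28 | aldol adduct C6H(OTES)–C7H(OH)–C11H(C13H2OPMB)–C12O2CH3, (1S,4R,5S,6S,10R), diastereomers at C7 and C11 | CC(C)(C)[Si](OCC[C@@H](C)[C@@H](OC(C)=O)CC[C@@]1(C)O[C@H]1[C@@H](O[Si](CC)(CC)CC)C(O)C(COCc2ccc(OC)cc2)C(=O)OC)(c1ccccc1)c1ccccc1 | intermediate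
29 | β-keto ester C6H(OTES)–C7(=O)–C11H(CH2OPMB)–CO2CH3, (1S,4R,5S,6R,10R), epimers at C11 | CC(C)(C)[Si](OCC[C@@H](C)[C@@H](OC(C)=O)CC[C@@]1(C)O[C@H]1[C@@H](O[Si](CC)(CC)CC)C(=O)C(COCc2ccc(OC)cc2)C(=O)OC)(c1ccccc1)c1ccccc1 | intermediate
30 | tetronic acid, 4-hydroxy-3-(4-methoxybenzyloxymethyl)furan-2(5H)-one ring (O–C6H–C7(OH)=C11–C12=O) carrying the C5–C8 chain with free C8H2OH, (1S,4R,5S,6R,10R) | OCC[C@@H](C)[C@@H](OC(C)=O)CC[C@@]1(C)O[C@H]1[C@H]1OC(=O)C(COCc2ccc(OC)cc2)=C1O | intermediate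
31 | enol triflate of 30 (C7–OSO2CF3), free C8H2OH, (1S,4R,5S,6R,10R) | OCC[C@@H](C)[C@@H](OC(C)=O)CC[C@@]1(C)O[C@H]1[C@H]1OC(=O)C(COCc2ccc(OC)cc2)=C1OS(=O)(=O)C(F)(F)F | intermediate
32 | triflate aldehyde, 31 with C8H=O | O=CC[C@@H](C)[C@@H](OC(C)=O)CC[C@@]1(C)O[C@H]1[C@H]1OC(=O)C(COCc2ccc(OC)cc2)=C1OS(=O)(=O)C(F)(F)F | intermediate
33 | (1S,4R,5S,6S,10R)-1-acetoxy-4,5-epoxy-8-hydroxy-13-(4-methoxybenzyloxy)germacr-7(11)-en-12,6-olide, C8 epimers | OC1C[C@@H](C)[C@@H](OC(C)=O)CC[C@@]2(C)O[C@H]2[C@H]2OC(=O)C(COCc3ccc(OC)cc3)=C12 | intermediate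
34 | (1S,4R,5S,6S,10R)-1-acetoxy-4,5-epoxy-13-(4-methoxybenzyloxy)-8-oxogermacr-7(11)-en-12,6-olide | O=C1C[C@@H](C)[C@@H](OC(C)=O)CC[C@@]2(C)O[C@H]2[C@H]2OC(=O)C(COCc3ccc(OC)cc3)=C12 | intermediate
35 | (1S,4R,5S,6S,8S,10R)-1-acetoxy-4,5-epoxy-8-hydroxy-13-(4-methoxybenzyloxy)germacr-7(11)-en-12,6-olide | O[C@H]1C[C@@H](C)[C@@H](OC(C)=O)CC[C@@]2(C)O[C@H]2[C@H]2OC(=O)C(COCc3ccc(OC)cc3)=C12 | intermediate
36 | 8-O-tiglate of 35 | C/C=C(\C)C(=O)O[C@H]1C[C@@H](C)[C@@H](OC(C)=O)CC[C@@]2(C)O[C@H]2[C@H]2OC(=O)C(COCc3ccc(OC)cc3)=C12 | intermediate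
37 | (1S,4R,5S,6S,8S,10R)-1-acetoxy-4,5-epoxy-13-hydroxy-8-tigloyloxygermacr-7(11)-en-12,6-olide | C/C=C(\C)C(=O)O[C@H]1C[C@@H](C)[C@@H](OC(C)=O)CC[C@@]2(C)O[C@H]2[C@H]2OC(=O)C(CO)=C12 | intermediate
38 | CNP0287840.1, (1S,4R,5S,6S,8S,10R)-1,13-diacetoxy-4,5-epoxy-8-tigloyloxygermacr-7(11)-en-12,6-olide | C/C=C(\C)C(=O)O[C@H]1C[C@@H](C)[C@@H](OC(C)=O)CC[C@@]2(C)O[C@H]2[C@H]2OC(=O)C(COC(C)=O)=C12 | target

**Step count and risks**
Total step count: 26. Longest linear sequence: 24 steps (nerol 1 to 38 through steps 1–3, 5–15 and 17–26; steps 4 and 16 are side branches).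

The three steps most likely to fail:

Step 19 (one-pot desilylation, lactonisation and triflation). The risks are attack of a free tetronic acid on the neighbouring epoxide and imperfect selectivity between enolate and primary alcohol. The fallback sets out from 29 and triflates before any hydroxyl is unmasked. Deprotonation with KN(SiMe3)2 and 18-crown-6 at −78 °C (non-chelated enolate) and trapping with PhNTf2 gives the acyclic (E)-enol triflate F1, in which C6 is cis to the methyl ester. Buffered Bu4NF/AcOH then removes both silyl groups and the C6 hydroxyl closes directly onto the ester. This comes back to the route at 31 without a tetronic acid ever being formed.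

Step 21 (ten-membered ring closure by chromium-mediated carbonyl addition). If the alkenylchromium does not close the ring, the C7–C8 bond is made instead by palladium-catalysed acylation. The fallback sets out from 31. Pd(PPh3)4 (zerovalent palladium), Me3SnSnMe3 and LiCl convert the triflate into the vinylstannane alcohol F2. TEMPO with PhI(OAc)2 in aqueous MeCN oxidises the primary alcohol to the stannyl carboxylic acid F3. 1-Chloro-N,N,2-trimethylprop-1-en-1-amine gives the acid chloride F4 under neutral conditions. F4 undergoes intramolecular acyl Stille coupling (Pd2(dba)3, tri(2-furyl)phosphine, toluene, high dilution) and comes back to the route at ketone 34.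

Step 23 (reagent-controlled reduction inside a conformationally biased ring). If the ring overrides the catalyst and the reduction of 34 delivers the 8R alcohol F5, the fallback sets out from 34 and keeps that epimer. F5 is esterified with tiglic acid under Mitsunobu conditions (PPh3, diisopropyl azodicarboxylate, toluene, 0 °C), which installs the tiglate with inversion at C8 and comes back to the route at 36.

**Further compounds**
F1 | step 19 | acyclic (E)-enol triflate of 29 (C7–OTf trans to CO2CH3, C6 cis to CO2CH3), silyl ethers retained | CC(C)(C)[Si](OCC[C@@H](C)[C@@H](OC(C)=O)CC[C@@]1(C)O[C@H]1[C@@H](O[Si](CC)(CC)CC)/C(OS(=O)(=O)C(F)(F)F)=C(/COCc2ccc(OC)cc2)C(=O)OC)(c1ccccc1)c1ccccc1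
F2 | step 21 | vinylstannane alcohol, 31 with C7–SnMe3 in place of C7–OTf | OCC[C@@H](C)[C@@H](OC(C)=O)CC[C@@]1(C)O[C@H]1[C@H]1OC(=O)C(COCc2ccc(OC)cc2)=C1[Sn](C)(C)C
F3 | step 21 | stannyl carboxylic acid, F2 with C8 as CO2H | OC(=O)C[C@@H](C)[C@@H](OC(C)=O)CC[C@@]1(C)O[C@H]1[C@H]1OC(=O)C(COCc2ccc(OC)cc2)=C1[Sn](C)(C)C
F4 | step 21 | acid chloride of F3 | ClC(=O)C[C@@H](C)[C@@H](OC(C)=O)CC[C@@]1(C)O[C@H]1[C@H]1OC(=O)C(COCc2ccc(OC)cc2)=C1[Sn](C)(C)C
F5 | step 23 | 8R alcohol, C8 epimer of 35 | O[C@@H]1C[C@@H](C)[C@@H](OC(C)=O)CC[C@@]2(C)O[C@H]2[C@H]2OC(=O)C(COCc3ccc(OC)cc3)=C12
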